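(The runs were computed with made-up constants; noise was put on by code.)

By 8.00 h the lean beta flask has made more target than the zeta flask, c(target) 14.7 mM against 12.9 mM, and the rich theta flask has made less, 9.15 mM. These flasks share one precatalyst charge and one reading time, so if the catalyst ages alike in them, its ageing cancels in a quotient. Beta over zeta reads 1.14: this is the inhibition ratio, the target made from a lean charge divided by the target made from a rich one, at equal time and equal precatalyst. A value above one is the mark of substrate inhibition.

| flask | substrate | precatalyst | remark | time |
|---|---|---|---|---|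
| zeta | 0.10 M | 10 µM | run made earlier |  |
| beta | 0.067 M | 10 µM | run made earlier |  |
| theta | 0.15 M | 10 µM | run made earlier |  |
| delta | 0.10 M | 15 µM | run made earlier |  |
| east | 0.10 M | 10 µM | one stirred flow tank at steady state, fed with the mixture as stated, mean residence time 25 h |  |
| south-east | 0.10 M (fed, over 25.0 h) | 10 µM | all but substrate at the start; substrate goes in evenly over 25.0 h, the run ends at 25 h | 25 h |
| north-east | 0.10 M | 10 µM | a closed flask charged with all of it at once and left for 25 h | 25 h |

| run | time / h | target / % | substrate / % |
|---|---|---|---|
| zeta | 2.00 | 2.6 | 97.9 |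
| zeta | 4.00 | 6.8 | 93.7 |
| zeta | 8.00 | 12.9 | 87.0 |
| zeta | 12.0 | 19.0 | 82.1 |
| zeta | 25.0 | 36.2 | 63.4 |
| beta | 2.50 | 5.7 | 93.6 |
| beta | 8.00 | 22.0 | 76.9 |
| beta | 15.0 | 40.9 | 57.6 |
| beta | 20.0 | 53.0 | 47.8 |
| beta | 30.0 | 70.4 | 29.8 |
| theta | 2.50 | 2.3 | 98.9 |
| theta | 5.00 | 4.2 | 95.9 |
| theta | 8.00 | 6.1 | 93.2 |
| theta | 15.0 | 12.1 | 88.6 |
| theta | 30.0 | 21.6 | 78.8 |
| delta | 2.50 | 6.0 | 95.7 |
| delta | 5.00 | 9.8 | 89.9 |
| delta | 8.00 | 16.4 | 84.6 |
| delta | 15.0 | 28.8 | 70.6 |
| delta | 30.0 | 52.9 | 46.5 |

(standard deviation of a reading: 0.5 percentage points)

- the stated concentrations are those of everything mixed, before any reaction; amounts are the same in each set-up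
- the analysis behind the earlier runs scatters by 0.5 percentage points, standard deviation
- the feed brings no volume worth counting
- the earlier runs were made in a closed, stirred flask

1. the set-up with the highest amount of target at the outlet or at the end, in percent of the substrate put in ("none" if the first two lie within 2 percentage points) (east / south-east / north-east / none)
2. amount of target at the outlet or at the end, in percent of the substrate put in, east
3. amount of target at the outlet or at the end, in percent of the substrate put in, south-east
4. amount of target at the outlet or at the end, in percent of the substrate put in, north-east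

North-east repeats the zeta recipe, so the estimate for it is the zeta reading, 36.2%. Were a flask to stay at the lean level throughout, the ratio read at 8.00 h would lift that to 41.4%, a gain of 5.2 percentage points, more than the margin. East, converting as zeta does, would hold c(substrate) near 63.8 mM, close to the beta charge.

The weak link is the lean end, which south-east must cross while its feed of 4.00 mM h⁻¹ builds up. The late readings reforge it. Between 20.0 h and 30.0 h the beta flask, at c(substrate) from 32.0 mM down to 20.0 mM, makes 1.17 mM h⁻¹. The zeta flask, between 12.0 h and 25.0 h, makes 1.32 mM h⁻¹. Their quotient, 0.881, reads below 1.14, but the beta window is the later one, so the lift is not counted on at the lean end. My commitment is therefore that the set-ups stay near the zeta reading and within 2 points of each other.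

The forecast gives 34% for east, 36.5% for south-east and 36.2% for north-east, with best none, on the ground that “substrate stays near the optimum, but the catalyst ages and the early ramp is starved”.

The flasks give 35.5% for east, 36.6% for south-east and 36.8% for north-east, so the best is none.

    substrate + enzyme → target + enzyme, rate k1*[substrate]*[enzyme]/(1 + ([substrate]/Km1) + ([substrate]/Ksi1)^2) (27.1 mM, 39.3 mM, k = 130 L mol⁻¹ s⁻¹)
    precatalyst ⇌ enzyme (K = 1.85, k = 1.44 × 10⁻⁵ s⁻¹)
    2 enzyme → spent catalyst (k = 358 L mol⁻¹ s⁻¹)

At 25.0 h south-east and north-east hold enzyme at 2.39% and 2.39%. The neighbour flask with 0.25 M of substrate also holds enzyme at 2.39%, and north-east over that neighbour gives an inhibition ratio of 1.92, higher than the 1.14 read at 8.00 h, the neighbour's target standing at 7.65%.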